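**Retrosynthetic overview**
- The target comes from its bis(benzyl ether) and primary silyl ether by desilylation and hydrogenolysis; the aryl ketone comes from oxidation of a benzylic carbinol.
- The tetrahydrofuran (second ring, formed last) is closed by 5-exo etherification of a 1,4-diol obtained by hydride opening of a trans,trans γ-butyrolactone. The lactone ring atoms map one-to-one onto the tetrahydrofuran.
- The bond from the ring to the syringyl carbinol carbon is made by a lactone-enolate aldol with O-benzylsyringaldehyde, anti to the neighbouring CH2OSi group.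
- The γ-aryl lactone (first ring) comes from the key C–C bond formation: an Evans syn aldol of a succinate imide with O-benzylvanillin, which sets the two adjacent ring stereocentres absolutely and lactonises.

Assumption: the exocyclic carbinol carbon made in step 7 is carried as an epimer mixture (left unspecified in the SMILES of 15 to 18), since step 10 removes it.

**Step 1**
Reactants: 1 (4S)-4-benzyl-1,3-oxazolidin-2-one; 2 methyl 4-chloro-4-oxobutanoate
Product: 4 methyl 4-[(4S)-4-benzyl-2-oxo-1,3-oxazolidin-3-yl]-4-oxobutanoate, via N-lithio oxazolidinone 3 (not isolated)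
Conditions: n-BuLi, THF, −78 °C; then 2, −78 → 0 °C
Reagents that add atoms: none
Why: N-acylation of the lithiated oxazolidinone by the acid chloride is fast at −78 °C and leaves the methyl ester untouched (imide formation, no new stereocentre).

**Step 2**
Reactants: 4 methyl 4-[(4S)-4-benzyl-2-oxo-1,3-oxazolidin-3-yl]-4-oxobutanoate; 5 4-(benzyloxy)-3-methoxybenzaldehyde
Product: 8 (4S)-4-benzyl-3-{(2S,3S)-2-[4-(benzyloxy)-3-methoxyphenyl]-5-oxooxolane-3-carbonyl}-1,3-oxazolidin-2-one, via Z boron enolate 6 (not isolated), via syn-aldol hydroxy ester 7 (not isolated)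
Conditions: Bu2BOTf, i-Pr2NEt, CH2Cl2, 0 °C; 5, −78 → 0 °C; pH 7 buffer/MeOH/30% H2O2, 0 °C; then PPTS (cat.), CH2Cl2, rt
Reagents that add atoms: none
Why: In this Evans syn aldol the Z boron enolate reacts through a chair Zimmerman–Traxler transition state on the face away from the auxiliary benzyl group, giving the (3S,4S) syn adduct that fixes the aryl-bearing carbon and its neighbour absolutely, and the γ-hydroxy ester then lactonises to the trans lactone without touching either centre.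

**Step 3**
Reactants: 8 (4S)-4-benzyl-3-{(2S,3S)-2-[4-(benzyloxy)-3-methoxyphenyl]-5-oxooxolane-3-carbonyl}-1,3-oxazolidin-2-one
Product: 9 (2S,3S)-2-[4-(benzyloxy)-3-methoxyphenyl]-5-oxooxolane-3-carboxylic acid
Conditions: LiOH·H2O, 30% H2O2, THF/H2O, 0 °C; Na2SO3; 1 M HCl to pH 2
Reagents that add atoms: hydrogen peroxide, OO
Why: Hydroperoxide attacks the exocyclic imide carbonyl selectively (oxazolidinone auxiliary cleavage), any lactone opened by hydroxide re-closes on acidification, and neither stereocentre epimerises at 0 °C.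

**Step 4**
Reactants: 9 (2S,3S)-2-[4-(benzyloxy)-3-methoxyphenyl]-5-oxooxolane-3-carboxylic acid
Product: 10 (4R,5S)-5-[4-(benzyloxy)-3-methoxyphenyl]-4-(hydroxymethyl)oxolan-2-one
Conditions: BH3·THF, THF, 0 °C → rt; MeOH quench
Reagents that add atoms: none
Why: Borane reduces a free carboxylic acid far faster than a lactone or an aryl benzyl ether (chemoselective borane reduction), and the non-basic medium avoids translactonisation.

**Step 5**
Reactants: 10 (4R,5S)-5-[4-(benzyloxy)-3-methoxyphenyl]-4-(hydroxymethyl)oxolan-2-one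
Product: 11 (4R,5S)-5-[4-(benzyloxy)-3-methoxyphenyl]-4-{[(tert-butyldimethylsilyl)oxy]methyl}oxolan-2-one
Conditions: TBSCl, imidazole, DMF, rt
Reagents that add atoms: tert-butyldimethylsilyl chloride, CC(C)(C)[Si](C)(C)Cl
Why: Silyl ether formation blocks the primary alcohol so that it can neither translactonise nor quench the enolate of the next step.

**Step 6**
Reactants: 12 4-hydroxy-3,5-dimethoxybenzaldehyde (syringaldehyde)
Product: 13 4-(benzyloxy)-3,5-dimethoxybenzaldehyde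
Conditions: BnBr, K2CO3, DMF, 60 °C
Reagents that add atoms: benzyl bromide, BrCc1ccccc1
Why: Williamson ether synthesis on the acidic phenol gives a benzyl ether that survives the later enolate, hydride and oxidation chemistry.

**Step 7**
Reactants: 11 (4R,5S)-5-[4-(benzyloxy)-3-methoxyphenyl]-4-{[(tert-butyldimethylsilyl)oxy]methyl}oxolan-2-one; 13 4-(benzyloxy)-3,5-dimethoxybenzaldehyde
Product: 15 (3R,4R,5S)-5-[4-(benzyloxy)-3-methoxyphenyl]-3-{[4-(benzyloxy)-3,5-dimethoxyphenyl](hydroxy)methyl}-4-{[(tert-butyldimethylsilyl)oxy]methyl}oxolan-2-one, via lithium enolate 14 (not isolated)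
Conditions: LiN(SiMe3)2, THF, −78 °C; 13, −78 °C; AcOH quench at −78 °C
Reagents that add atoms: none
Why: In this lactone-enolate aldol addition the aldehyde approaches the enolate face opposite the adjacent silyloxymethyl group, which sets the new ring stereocentre trans to it, while the exocyclic carbinol centre forms as a mixture that the later oxidation erases.

**Step 8**
Reactants: 15 (3R,4R,5S)-5-[4-(benzyloxy)-3-methoxyphenyl]-3-{[4-(benzyloxy)-3,5-dimethoxyphenyl](hydroxy)methyl}-4-{[(tert-butyldimethylsilyl)oxy]methyl}oxolan-2-one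
Product: 16 (1S,2R,3S)-1-[4-(benzyloxy)-3-methoxyphenyl]-3-{[4-(benzyloxy)-3,5-dimethoxyphenyl](hydroxy)methyl}-2-{[(tert-butyldimethylsilyl)oxy]methyl}butane-1,4-diol
Conditions: LiAlH4, THF, 0 °C; H2O/15% NaOH work-up
Reagents that add atoms: none
Why: LiAlH4 reduction opens the lactone to the 1,4-diol, leaves the silyl and benzyl ethers intact and touches none of the three ring-derived stereocentres.

**Step 9**
Reactants: 16 (1S,2R,3S)-1-[4-(benzyloxy)-3-methoxyphenyl]-3-{[4-(benzyloxy)-3,5-dimethoxyphenyl](hydroxy)methyl}-2-{[(tert-butyldimethylsilyl)oxy]methyl}butane-1,4-diol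
Product: 18 [4-(benzyloxy)-3,5-dimethoxyphenyl][(3S,4R,5S)-5-[4-(benzyloxy)-3-methoxyphenyl]-4-{[(tert-butyldimethylsilyl)oxy]methyl}oxolan-3-yl]methanol, via primary tosylate 17 (not isolated)
Conditions: TsCl (1.1 equiv), pyridine, CH2Cl2, 0 °C → rt, then 40 °C
Reagents that add atoms: none
Why: The only primary hydroxyl is sulfonylated selectively and is then displaced in a 5-exo-tet intramolecular Williamson etherification by the benzylic hydroxyl, which keeps its C–O bond and therefore its configuration, so the trans,trans pattern of the lactone is carried into the tetrahydrofuran.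

**Step 10**
Reactants: 18 [4-(benzyloxy)-3,5-dimethoxyphenyl][(3S,4R,5S)-5-[4-(benzyloxy)-3-methoxyphenyl]-4-{[(tert-butyldimethylsilyl)oxy]methyl}oxolan-3-yl]methanol
Product: 19 [4-(benzyloxy)-3,5-dimethoxyphenyl][(3S,4R,5S)-5-[4-(benzyloxy)-3-methoxyphenyl]-4-{[(tert-butyldimethylsilyl)oxy]methyl}oxolan-3-yl]methanone
Conditions: Dess–Martin periodinane, CH2Cl2, 0 °C → rt
Reagents that add atoms: none
Why: Dess–Martin oxidation turns the secondary benzylic alcohol into the aryl ketone under near-neutral conditions, converging both carbinol epimers and leaving the α-stereocentre in its thermodynamically preferred trans arrangement.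

**Step 11**
Reactants: 19 [4-(benzyloxy)-3,5-dimethoxyphenyl][(3S,4R,5S)-5-[4-(benzyloxy)-3-methoxyphenyl]-4-{[(tert-butyldimethylsilyl)oxy]methyl}oxolan-3-yl]methanone
Product: 20 [4-(benzyloxy)-3,5-dimethoxyphenyl][(3S,4R,5S)-5-[4-(benzyloxy)-3-methoxyphenyl]-4-(hydroxymethyl)oxolan-3-yl]methanone
Conditions: HF·pyridine, pyridine/THF, 0 °C → rt
Reagents that add atoms: none
Why: Fluoride-mediated desilylation with buffered HF·pyridine frees the primary alcohol without the basic conditions that could trigger β-alkoxy elimination next to the ketone.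

**Step 12**
Reactants: 20 [4-(benzyloxy)-3,5-dimethoxyphenyl][(3S,4R,5S)-5-[4-(benzyloxy)-3-methoxyphenyl]-4-(hydroxymethyl)oxolan-3-yl]methanone
Product: 21 (4-hydroxy-3,5-dimethoxyphenyl)[(3S,4R,5S)-5-(4-hydroxy-3-methoxyphenyl)-4-(hydroxymethyl)oxolan-3-yl]methanone
Conditions: H2 (1 atm), 10% Pd/C, EtOAc, rt, stopped at full conversion
Reagents that add atoms: none
Why: Catalytic hydrogenolysis cleaves both aryl benzyl ethers much faster than it attacks the aryl ketone or the cyclic benzylic ether under neutral conditions, releasing the target with all three stereocentres untouched.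

**Compound list**
1 | (4S)-4-benzyl-1,3-oxazolidin-2-one | O=C1N[C@@H](Cc2ccccc2)CO1 | starting material
2 | methyl 4-chloro-4-oxobutanoate | COC(=O)CCC(Cl)=O | starting material
3 | lithium (4S)-4-benzyl-2-oxo-1,3-oxazolidin-3-ide (not isolated) | O=C1[N-][C@@H](Cc2ccccc2)CO1.[Li+] | intermediate
4 | methyl 4-[(4S)-4-benzyl-2-oxo-1,3-oxazolidin-3-yl]-4-oxobutanoate | COC(=O)CCC(=O)N1[C@@H](Cc2ccccc2)COC1=O | intermediate
5 | 4-(benzyloxy)-3-methoxybenzaldehyde | COc1cc(C=O)ccc1OCc1ccccc1 | starting material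
6 | methyl (3Z)-4-[(4S)-4-benzyl-2-oxo-1,3-oxazolidin-3-yl]-4-[(dibutylboranyl)oxy]but-3-enoate (not isolated) | COC(=O)C/C=C(\OB(CCCC)CCCC)N1[C@@H](Cc2ccccc2)COC1=O | intermediate
7 | methyl (3S,4S)-3-{[(4S)-4-benzyl-2-oxo-1,3-oxazolidin-3-yl]carbonyl}-4-[4-(benzyloxy)-3-methoxyphenyl]-4-hydroxybutanoate (not isolated) | COc1cc([C@@H](O)[C@H](CC(=O)OC)C(=O)N2[C@@H](Cc3ccccc3)COC2=O)ccc1OCc1ccccc1 | intermediate
8 | (4S)-4-benzyl-3-{(2S,3S)-2-[4-(benzyloxy)-3-methoxyphenyl]-5-oxooxolane-3-carbonyl}-1,3-oxazolidin-2-one | COc1cc([C@H]2OC(=O)C[C@@H]2C(=O)N3[C@@H](Cc4ccccc4)COC3=O)ccc1OCc1ccccc1 | intermediate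
9 | (2S,3S)-2-[4-(benzyloxy)-3-methoxyphenyl]-5-oxooxolane-3-carboxylic acid | COc1cc([C@H]2OC(=O)C[C@@H]2C(=O)O)ccc1OCc1ccccc1 | intermediate
10 | (4R,5S)-5-[4-(benzyloxy)-3-methoxyphenyl]-4-(hydroxymethyl)oxolan-2-one | COc1cc([C@H]2OC(=O)C[C@@H]2CO)ccc1OCc1ccccc1 | intermediate
11 | (4R,5S)-5-[4-(benzyloxy)-3-methoxyphenyl]-4-{[(tert-butyldimethylsilyl)oxy]methyl}oxolan-2-one | COc1cc([C@H]2OC(=O)C[C@@H]2CO[Si](C)(C)C(C)(C)C)ccc1OCc1ccccc1 | intermediate
12 | 4-hydroxy-3,5-dimethoxybenzaldehyde | COc1cc(C=O)cc(OC)c1O | starting material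
13 | 4-(benzyloxy)-3,5-dimethoxybenzaldehyde | COc1cc(C=O)cc(OC)c1OCc1ccccc1 | intermediate
14 | lithium enolate of 11 (not isolated) | COc1cc([C@H]2OC([O-])=C[C@@H]2CO[Si](C)(C)C(C)(C)C)ccc1OCc1ccccc1.[Li+] | intermediate
15 | (3R,4R,5S)-5-[4-(benzyloxy)-3-methoxyphenyl]-3-{[4-(benzyloxy)-3,5-dimethoxyphenyl](hydroxy)methyl}-4-{[(tert-butyldimethylsilyl)oxy]methyl}oxolan-2-one, both carbinol epimers | COc1cc([C@H]2OC(=O)[C@@H](C(O)c3cc(OC)c(OCc4ccccc4)c(OC)c3)[C@@H]2CO[Si](C)(C)C(C)(C)C)ccc1OCc1ccccc1 | intermediate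
16 | (1S,2R,3S)-1-[4-(benzyloxy)-3-methoxyphenyl]-3-{[4-(benzyloxy)-3,5-dimethoxyphenyl](hydroxy)methyl}-2-{[(tert-butyldimethylsilyl)oxy]methyl}butane-1,4-diol, both carbinol epimers | COc1cc([C@@H](O)[C@@H](CO[Si](C)(C)C(C)(C)C)[C@@H](CO)C(O)c2cc(OC)c(OCc3ccccc3)c(OC)c2)ccc1OCc1ccccc1 | intermediate
17 | 4-O-(4-methylbenzenesulfonate) of 16 at the primary hydroxyl (not isolated) | COc1cc([C@@H](O)[C@@H](CO[Si](C)(C)C(C)(C)C)[C@@H](COS(=O)(=O)c2ccc(C)cc2)C(O)c2cc(OC)c(OCc3ccccc3)c(OC)c2)ccc1OCc1ccccc1 | intermediate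
18 | [4-(benzyloxy)-3,5-dimethoxyphenyl][(3S,4R,5S)-5-[4-(benzyloxy)-3-methoxyphenyl]-4-{[(tert-butyldimethylsilyl)oxy]methyl}oxolan-3-yl]methanol, both carbinol epimers, all-trans ring | COc1cc([C@H]2OC[C@@H](C(O)c3cc(OC)c(OCc4ccccc4)c(OC)c3)[C@@H]2CO[Si](C)(C)C(C)(C)C)ccc1OCc1ccccc1 | intermediate
19 | [4-(benzyloxy)-3,5-dimethoxyphenyl][(3S,4R,5S)-5-[4-(benzyloxy)-3-methoxyphenyl]-4-{[(tert-butyldimethylsilyl)oxy]methyl}oxolan-3-yl]methanone | COc1cc([C@H]2OC[C@@H](C(=O)c3cc(OC)c(OCc4ccccc4)c(OC)c3)[C@@H]2CO[Si](C)(C)C(C)(C)C)ccc1OCc1ccccc1 | intermediate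
20 | [4-(benzyloxy)-3,5-dimethoxyphenyl][(3S,4R,5S)-5-[4-(benzyloxy)-3-methoxyphenyl]-4-(hydroxymethyl)oxolan-3-yl]methanone | COc1cc([C@H]2OC[C@@H](C(=O)c3cc(OC)c(OCc4ccccc4)c(OC)c3)[C@@H]2CO)ccc1OCc1ccccc1 | intermediate
21 | (4-hydroxy-3,5-dimethoxyphenyl)[(3S,4R,5S)-5-(4-hydroxy-3-methoxyphenyl)-4-(hydroxymethyl)oxolan-3-yl]methanone, all-trans ring | COc1cc([C@H]2OC[C@@H](C(=O)c3cc(OC)c(O)c(OC)c3)[C@@H]2CO)ccc1O | target

**Totals**
Total step count: 12. Longest linear sequence: 11 steps (steps 1 to 5 and 7 to 12); step 6 is a one-step side branch.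

**Three steps most likely to fail, with fallbacks**

Step 9 (selective tosylation and ring closure of a triol). The two electron-rich benzylic alcohols may also be sulfonylated and ionise. The fallback sets out from 15 and comes back at 18. The carbinol of 15 is silylated (Et3SiOTf, 2,6-lutidine, CH2Cl2, −78 °C) to (3R,4R,5S)-5-[4-(benzyloxy)-3-methoxyphenyl]-3-{[4-(benzyloxy)-3,5-dimethoxyphenyl](triethylsilyloxy)methyl}-4-{[(tert-butyldimethylsilyl)oxy]methyl}oxolan-2-one F6. LiAlH4 (THF, 0 °C) then gives a plain 1,4-diol, (1S,2R,3S)-1-[4-(benzyloxy)-3-methoxyphenyl]-3-{[4-(benzyloxy)-3,5-dimethoxyphenyl](triethylsilyloxy)methyl}-2-{[(tert-butyldimethylsilyl)oxy]methyl}butane-1,4-diol F7. Mitsunobu cyclodehydration (PPh3, DIAD, THF, 0 °C → rt) activates the primary hydroxyl and closes the ring with retention at the benzylic carbon to (3S,4R,5S)-5-[4-(benzyloxy)-3-methoxyphenyl]-3-{[4-(benzyloxy)-3,5-dimethoxyphenyl](triethylsilyloxy)methyl}-4-{[(tert-butyldimethylsilyl)oxy]methyl}oxolane F8. Selective removal of the triethylsilyl group (PPTS, MeOH/CH2Cl2, 0 °C) returns 18.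

Step 7 (lactone-enolate aldol with an electron-rich aldehyde). Retro-aldol or low conversion is possible. The fallback sets out from 13 and 11 and comes back at 15, replacing the aldol by an irreversible crossed Claisen acylation followed by ketone reduction. Aldehyde 13 is oxidised (NaClO2, NaH2PO4, 2-methyl-2-butene, t-BuOH/H2O) to 4-(benzyloxy)-3,5-dimethoxybenzoic acid F3. This is coupled with MeNHOMe·HCl (EDC·HCl, Et3N, CH2Cl2) to 4-(benzyloxy)-N,3,5-trimethoxy-N-methylbenzamide F4. Enolate 14, made from 11 as in step 7, is acylated with F4 (THF, −78 → 0 °C) to the thermodynamically trans β-keto lactone (3R,4R,5S)-3-[4-(benzyloxy)-3,5-dimethoxybenzoyl]-5-[4-(benzyloxy)-3-methoxyphenyl]-4-{[(tert-butyldimethylsilyl)oxy]methyl}oxolan-2-one F5. NaBH4 (MeOH, −20 °C) reduces only the aryl ketone and gives 15.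

Step 2 (auxiliary aldol and lactonisation). The electron-rich aldehyde may react sluggishly or the adduct may revert. The fallback sets out from 5 and comes back at 9. Aldehyde 5 is condensed with succinic anhydride (ZnCl2, Et3N, CH2Cl2, rt; the trans isomer is purified by crystallisation) to racemic trans-2-[4-(benzyloxy)-3-methoxyphenyl]-5-oxooxolane-3-carboxylic acid F1. This is resolved by crystallisation with one enantiomer of 1-phenylethylamine, chosen by a small salt screen, as 1-phenylethylammonium (2S,3S)-2-[4-(benzyloxy)-3-methoxyphenyl]-5-oxooxolane-3-carboxylate F2. Acidification (1 M HCl, EtOAc) returns 9.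

**Further compounds**
F1 | step 2 | racemic trans-2-[4-(benzyloxy)-3-methoxyphenyl]-5-oxooxolane-3-carboxylic acid, (2S,3S) and (2R,3R) pair | COc1cc([C@H]2OC(=O)C[C@@H]2C(=O)O)ccc1OCc1ccccc1.COc1cc([C@@H]2OC(=O)C[C@H]2C(=O)O)ccc1OCc1ccccc1
F2 | step 2 | 1-phenylethylammonium (2S,3S)-2-[4-(benzyloxy)-3-methoxyphenyl]-5-oxooxolane-3-carboxylate, hand of the single amine enantiomer not drawn | CC([NH3+])c1ccccc1.COc1cc([C@H]2OC(=O)C[C@@H]2C([O-])=O)ccc1OCc1ccccc1
F3 | step 7 | 4-(benzyloxy)-3,5-dimethoxybenzoic acid | COc1cc(C(=O)O)cc(OC)c1OCc1ccccc1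
F4 | step 7 | 4-(benzyloxy)-N,3,5-trimethoxy-N-methylbenzamide | CON(C)C(=O)c1cc(OC)c(OCc2ccccc2)c(OC)c1
F5 | step 7 | (3R,4R,5S)-3-[4-(benzyloxy)-3,5-dimethoxybenzoyl]-5-[4-(benzyloxy)-3-methoxyphenyl]-4-{[(tert-butyldimethylsilyl)oxy]methyl}oxolan-2-one | COc1cc([C@H]2OC(=O)[C@@H](C(=O)c3cc(OC)c(OCc4ccccc4)c(OC)c3)[C@@H]2CO[Si](C)(C)C(C)(C)C)ccc1OCc1ccccc1
F6 | step 9 | (3R,4R,5S)-5-[4-(benzyloxy)-3-methoxyphenyl]-3-{[4-(benzyloxy)-3,5-dimethoxyphenyl](triethylsilyloxy)methyl}-4-{[(tert-butyldimethylsilyl)oxy]methyl}oxolan-2-one, both silyloxy epimers | COc1cc([C@H]2OC(=O)[C@@H](C(O[Si](CC)(CC)CC)c3cc(OC)c(OCc4ccccc4)c(OC)c3)[C@@H]2CO[Si](C)(C)C(C)(C)C)ccc1OCc1ccccc1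
F7 | step 9 | (1S,2R,3S)-1-[4-(benzyloxy)-3-methoxyphenyl]-3-{[4-(benzyloxy)-3,5-dimethoxyphenyl](triethylsilyloxy)methyl}-2-{[(tert-butyldimethylsilyl)oxy]methyl}butane-1,4-diol, both silyloxy epimers | COc1cc([C@@H](O)[C@@H](CO[Si](C)(C)C(C)(C)C)[C@@H](CO)C(O[Si](CC)(CC)CC)c2cc(OC)c(OCc3ccccc3)c(OC)c2)ccc1OCc1ccccc1
F8 | step 9 | (3S,4R,5S)-5-[4-(benzyloxy)-3-methoxyphenyl]-3-{[4-(benzyloxy)-3,5-dimethoxyphenyl](triethylsilyloxy)methyl}-4-{[(tert-butyldimethylsilyl)oxy]methyl}oxolane, both silyloxy epimers | COc1cc([C@H]2OC[C@@H](C(O[Si](CC)(CC)CC)c3cc(OC)c(OCc4ccccc4)c(OC)c3)[C@@H]2CO[Si](C)(C)C(C)(C)C)ccc1OCc1ccccc1
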